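**Plan**

1. Atoms are numbered in the order of the target SMILES (C1 exocyclic CH2, C2 its ring carbon, C5 and C10 the pyran stereocentres, O9 the pyran oxygen, C14–C17 the cyclobutane). The retrosynthesis cuts C1=C2 (methylenation), takes C15–C16 back to a cyclobutenyl ketone, then cuts C14–C15 and C16–C17 together.
2. Enabling feature: the cyclobutane C14–C15–C16–C17 shares its C14–C15 edge with the nine-membered carbocycle (C2, C3, C4, C5, C10, C12, C13, C14, C15). A terminal alkyne C15≡C16 on the C5 arm and the alkene C14=C17 of the homoprenyl arm on C10 can therefore close both rings in one gold(I) enyne [2+2] event.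
3. The seco-enyne is cut at C2–C15 (ethynyl addition), at O9–C8 and C6–C7 (pyran: cyclodehydration and reductive Knoevenagel alkylation of isobutyrylfilicinic acid) and at C4–C5 (opening of epoxygeraniol).
4. Forward: the trione ring comes from phloroglucinol; the chain is joined as epoxygeraniol + C3 acetal Grignard, + trione, + ethyne; the rings arise as pyran first, then nine-membered ring and cyclobutene in one step.
5. Stereochemistry: C5 and C10 from Sharpless epoxidation and SN2 opening with inversion at C5; C14 by substrate control in the gold step; C15 by base equilibration to the trans ring fusion.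

Key step: step 11

Assumption: the C2 carbinol centre is temporary (it becomes a ketone before the end), so the ethynylation is run without stereocontrol and the four compounds from the propargylic alcohol to the allylic alcohol are carried as pairs of C2 epimers, with C2 left unspecified in their SMILES.

**Route**

Step 1
Reactants: 1 phloroglucinol
Product: 2 isobutyrylphloroglucinol
Conditions: isobutyryl chloride (1.1 equiv), AlCl3 (3 equiv), PhNO2/CH2Cl2, 0 → 50 °C; aq. HCl
Reagents that add atoms: isobutyryl chloride, CC(C)C(=O)Cl
Why: Friedel–Crafts acylation of the electron-rich arene, which stops at the mono-ketone because the chelated acyl group deactivates the ring.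

Step 2
Reactants: 2 isobutyrylphloroglucinol
Product: 4 isobutyrylfilicinic acid, via C-monomethyl ketone 3 (not isolated)
Conditions: NaOMe (3 equiv), MeI (2.2 equiv), MeOH, 0 → 23 °C
Reagents that add atoms: iodomethane, CI
Why: Dearomatising C-methylation of the phloroglucinolate, in which the second methyl group prefers the already methylated, more electron-rich carbon and so gives the gem-dimethyl trione; under-, over- and 3,5-dimethylated material is removed by chromatography.

Step 3
Reactants: 5 geraniol
Product: 6 (2S,3S)-2,3-epoxygeraniol
Conditions: Ti(OiPr)4 (5 mol%), L-(+)-diethyl tartrate (6 mol%), t-BuOOH (2 equiv), 4 Å MS, CH2Cl2, −20 °C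
Reagents that add atoms: tert-butyl hydroperoxide, CC(C)(C)OO
Why: Sharpless asymmetric epoxidation, in which the L-tartrate titanium complex epoxidises only the allylic alkene and gives the (2S,3S)-epoxide, fixing the C–O bond of the future C10 and the configuration from which C5 is derived.

Step 4
Reactants: 6 (2S,3S)-2,3-epoxygeraniol; 7 2-(2-bromoethyl)-1,3-dioxolane
Product: 9 acetal 1,3-diol, via Grignard reagent 8 (not isolated)
Conditions: 7 (3.5 equiv), Mg, THF, 25–30 °C; then CuI (10 mol%), 6, THF, −30 → 0 °C; aq. NH4Cl
Reagents that add atoms: none
Why: Copper-catalysed SN2 opening of the 2,3-epoxy alcohol by the Grignard reagent at the less substituted CH carbon gives the 1,3-diol with inversion, which sets C5 as R while the tertiary C10–O bond stays intact.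

Step 5
Reactants: 9 acetal 1,3-diol
Product: 10 β-hydroxy aldehyde
Conditions: TEMPO (10 mol%), PhI(OAc)2 (1.1 equiv), CH2Cl2, 0 → 23 °C; used crude
Reagents that add atoms: none
Why: Oxoammonium (TEMPO) oxidation takes the primary alcohol to the aldehyde and leaves the tertiary alcohol, the acetal and the alkene alone, and the non-basic conditions with immediate use protect the α-centre C5.

Step 6
Reactants: 10 β-hydroxy aldehyde; 4 isobutyrylfilicinic acid
Product: 12 C-alkylated trione, via alkylidene trione 11 (not isolated)
Conditions: Hantzsch ester (1.2 equiv), L-proline (10 mol%), CH2Cl2, 0 → 23 °C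
Reagents that add atoms: none
Why: Three-component reductive Knoevenagel alkylation, in which the aldehyde condenses at the only free ring CH of the trione and the alkylidene is reduced at once by hydride transfer from the dihydropyridine, forming C6–C7 without bis-adduct and leaving little time for C5 to enolise (a C5 epimer would be a separable diastereomer because C10 is fixed).

Step 7
Reactants: 12 C-alkylated trione
Product: 13 pyran acetal
Conditions: PPTS (10 mol%), 4 Å MS, toluene, 60 °C
Reagents that add atoms: none
Why: Acid-catalysed cyclodehydration of the δ-hydroxy triketone through its six-membered hemiketal closes O9–C8 without ever breaking the C10–O bond, so C10 keeps its configuration, and closure should go to C8 because the C31 oxygen is held as the hydrogen-bonded enol of the isobutyryl group, which leaves C8 as the ketone-like carbonyl.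

Step 8
Reactants: 13 pyran acetal
Product: 14 pyran aldehyde
Conditions: 1 M aq. HCl, THF, 23 °C
Reagents that add atoms: water, O
Why: Acid hydrolysis of the dioxolane, to which the vinylogous ester of the pyran and the trisubstituted alkene are stable at room temperature.

Step 9
Reactants: 14 pyran aldehyde; 15 ethynylmagnesium bromide
Product: 16 propargylic alcohol (both C2 epimers)
Conditions: 15 (3.5 equiv), THF, −40 → 0 °C; aq. NH4Cl
Reagents that add atoms: none
Why: Grignard addition to the aldehyde, in which the first equivalent deprotonates the acidic enol and the magnesium trionate so formed is inert to further addition, so that only C2–C15 is made and no control at C2 is needed.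

Step 10
Reactants: 16 propargylic alcohol
Product: 17 seco-enyne silyl ether (both C2 epimers)
Conditions: TBSCl (1.5 equiv), imidazole (3 equiv), DMF, 23 °C; aqueous work-up
Reagents that add atoms: tert-butyldimethylsilyl chloride, CC(C)(C)[Si](C)(C)Cl
Why: Silylation of the secondary alcohol (the chelated enol is slow to react and any silyl enol ether falls off on work-up) blocks Meyer–Schuster rearrangement of the propargylic alcohol under gold catalysis.

Step 11
Reactants: 17 seco-enyne silyl ether
Product: 18 tetracyclic cyclobutene silyl ether
Conditions: [(t-BuXPhos)Au(MeCN)]BArF4 (5 mol%), 3 Å MS, CH2Cl2, 23 °C, slow addition of 17 to a final 2 mM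
Reagents that add atoms: none
Why: The cationic gold(I) centre π-activates the terminal alkyne, the alkene attacks the internal carbon C15 through its CH terminus C14 so that positive charge builds on the tertiary carbon C17, and the cyclopropyl gold carbene so formed ring-expands with C16–C17 bonding and release of the catalyst. The closest known reaction type is the gold(I)-catalysed formal [2+2] cycloaddition of terminal alkynes with alkenes, including its intramolecular form on large 1,n-enynes (n from 10 upward) that gives cyclobutene-fused rings of nine and more members; an aliphatic alkyne on a wholly sp3 tether sits at the limit of that scope. The nine-membered ring closes in the 9-exo-dig attack of C14 on C15 and the cyclobutene in the ring expansion that joins C16 to C17 in the same intermediate, so the tether ends are exactly the carbons that the intermolecular regiochemistry would join. C14 is the only new stereocentre and is set by the alkene face that the folded tether presents, which the diequatorial C5 and C10 arms and the axial C10 methyl group of the pyran should bias toward the caryophyllane-like ring conformation (substrate control), the C2 silyl ether being a bystander. The step needs exo-dig regiochemistry, ring closure faster than oligomerisation and no attack of the enol on the alkyne, which the cation-stabilising CMe2 terminus, the bulky phosphine with a non-coordinating anion under high dilution, and the hydrogen-bonded, weakly nucleophilic enol are meant to secure.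

Step 12
Reactants: 18 tetracyclic cyclobutene silyl ether
Product: 19 cyclobutenyl carbinol (both C2 epimers)
Conditions: HF·pyridine, pyridine, THF, 0 → 23 °C
Reagents that add atoms: none
Why: Fluoride cleavage of the silyl ether under buffered, weakly acidic conditions that neither disturb the trione nor ionise the allylic carbinol.

Step 13
Reactants: 19 cyclobutenyl carbinol
Product: 20 cyclobutenyl ketone
Conditions: activated MnO2 (20 equiv), CH2Cl2, 23 °C
Reagents that add atoms: none
Why: Manganese dioxide oxidises only the allylic alcohol, which merges both C2 epimers into one enone and spares the enolised trione.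

Step 14
Reactants: 20 cyclobutenyl ketone
Product: 22 trans-fused ketone, via cis-fused ketone 21 (not isolated)
Conditions: H2 (1 atm), 5% Pd/C, EtOAc, 23 °C; filter; DBU (3 equiv), toluene, 50 °C; dilute acid work-up
Reagents that add atoms: none
Why: Catalytic hydrogenation saturates the strained conjugated C15=C16 bond (the remaining C=C bonds are tetrasubstituted push–pull alkenes), expected from the face of the C14 hydrogen to give the cis ring fusion, and enolate equilibration with DBU then epimerises C15 to the thermodynamically preferred trans-fused bicyclo[7.2.0]undecanone, setting C15 as S.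

Step 15
Reactants: 22 trans-fused ketone
Product: 23 target CNP0497637.1
Conditions: Ph3PCH3Br (5 equiv), KOtBu (4.8 equiv), THF, 0 → 50 °C; aq. NH4Cl
Reagents that add atoms: methyltriphenylphosphonium bromide, C[P+](c1ccccc1)(c1ccccc1)c1ccccc1.[Br-]
Why: Wittig methylenation, in which one equivalent of ylide deprotonates the enol, the trionate carbonyls stay inert and the C2 ketone becomes the exocyclic methylene, while C15 is already at its thermodynamic configuration and cannot be scrambled by the base.

**Compound list**

1 | phloroglucinol | Oc1cc(O)cc(O)c1 | starting material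
2 | 2-methyl-1-(2,4,6-trihydroxyphenyl)propan-1-one (isobutyrylphloroglucinol) | CC(C)C(=O)c1c(O)cc(O)cc1O | intermediate
3 | 2-methyl-1-(2,4,6-trihydroxy-3-methylphenyl)propan-1-one (C-monomethyl ketone, not isolated) | CC(C)C(=O)c1c(O)cc(O)c(C)c1O | intermediate
4 | isobutyrylfilicinic acid, 3,5-dihydroxy-6,6-dimethyl-2-(2-methylpropanoyl)cyclohexa-2,4-dien-1-one | CC(C)C(=O)C1=C(O)C=C(O)C(C)(C)C1=O | intermediate
5 | geraniol | CC(C)=CCC/C(C)=C/CO | starting material
6 | [(2S,3S)-3-methyl-3-(4-methylpent-3-en-1-yl)oxiran-2-yl]methanol ((2S,3S)-2,3-epoxygeraniol) | OC[C@@H]1O[C@@]1(C)CCC=C(C)C | intermediate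
7 | 2-(2-bromoethyl)-1,3-dioxolane | BrCCC1OCCO1 | starting material
8 | [2-(1,3-dioxolan-2-yl)ethyl]magnesium bromide (not isolated) | Br[Mg]CCC1OCCO1 | intermediate
9 | (2R,3S)-2-[2-(1,3-dioxolan-2-yl)ethyl]-3,7-dimethyloct-6-ene-1,3-diol | O1CCOC1CC[C@H](CO)[C@@](C)(O)CCC=C(C)C | intermediate
10 | (2S,3S)-2-[2-(1,3-dioxolan-2-yl)ethyl]-3-hydroxy-3,7-dimethyloct-6-enal | O1CCOC1CC[C@H](C=O)[C@@](C)(O)CCC=C(C)C | intermediate
11 | Knoevenagel alkylidene of 4 and 10, exocyclic C6=C7 with geometry left open, (2R,3S) in the chain (not isolated) | O1CCOC1CC[C@H](C=C2C(=O)C(C)(C)C(=O)C(C(=O)C(C)C)=C2O)[C@@](C)(O)CCC=C(C)C | intermediate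
12 | 4-{(2R,3S)-2-[2-(1,3-dioxolan-2-yl)ethyl]-3-hydroxy-3,7-dimethyloct-6-en-1-yl}-3,5-dihydroxy-6,6-dimethyl-2-(2-methylpropanoyl)cyclohexa-2,4-dien-1-one | O1CCOC1CC[C@H](CC2=C(O)C(C)(C)C(=O)C(C(=O)C(C)C)=C2O)[C@@](C)(O)CCC=C(C)C | intermediate
13 | (2S,3R)-3-[2-(1,3-dioxolan-2-yl)ethyl]-5-hydroxy-2,8,8-trimethyl-2-(4-methylpent-3-en-1-yl)-6-(2-methylpropanoyl)-3,4-dihydro-2H-chromen-7(8H)-one | O1CCOC1CC[C@@H]1CC2=C(O[C@@]1(C)CCC=C(C)C)C(C)(C)C(=O)C(C(=O)C(C)C)=C2O | intermediate
14 | 3-[(2S,3R)-5-hydroxy-2,8,8-trimethyl-2-(4-methylpent-3-en-1-yl)-6-(2-methylpropanoyl)-7-oxo-3,4,7,8-tetrahydro-2H-chromen-3-yl]propanal | O=CCC[C@@H]1CC2=C(O[C@@]1(C)CCC=C(C)C)C(C)(C)C(=O)C(C(=O)C(C)C)=C2O | intermediate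
15 | ethynylmagnesium bromide | C#C[Mg]Br | starting material
16 | (2S,3R)-5-hydroxy-3-(3-hydroxypent-4-yn-1-yl)-2,8,8-trimethyl-2-(4-methylpent-3-en-1-yl)-6-(2-methylpropanoyl)-3,4-dihydro-2H-chromen-7(8H)-one, both carbinol (C2) epimers | C#CC(O)CC[C@@H]1CC2=C(O[C@@]1(C)CCC=C(C)C)C(C)(C)C(=O)C(C(=O)C(C)C)=C2O | intermediate
17 | tert-butyldimethylsilyl ether of 16 (seco-enyne: silyloxy-pentynyl arm on C5, homoprenyl arm on C10), both C2 epimers | C#CC(O[Si](C)(C)C(C)(C)C)CC[C@@H]1CC2=C(O[C@@]1(C)CCC=C(C)C)C(C)(C)C(=O)C(C(=O)C(C)C)=C2O | intermediate
18 | tetracyclic cyclobutene: pyran-fused nine-membered ring carrying the 3,3-dimethylcyclobutene C14–C15=C16–C17 and the C2 silyl ether; 5R,10S,14S (the C14 descriptor is S only because C15 is sp2; the atom has the target geometry), both C2 epimers | CC(C)(C)[Si](C)(C)OC1CC[C@@H]2CC3=C(O[C@@]2(C)CC[C@@H]2C1=CC2(C)C)C(C)(C)C(=O)C(C(=O)C(C)C)=C3O | intermediate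
19 | C2 allylic alcohol of 18 after desilylation; 5R,10S,14S, both C2 epimers | OC1CC[C@@H]2CC3=C(O[C@@]2(C)CC[C@@H]2C1=CC2(C)C)C(C)(C)C(=O)C(C(=O)C(C)C)=C3O | intermediate
20 | cyclobutenyl ketone (C2=O conjugated with C15=C16); 5R,10S,14S | O=C1CC[C@@H]2CC3=C(O[C@@]2(C)CC[C@@H]2C1=CC2(C)C)C(C)(C)C(=O)C(C(=O)C(C)C)=C3O | intermediate
21 | cis-fused C2 ketone; 5R,10S,14R,15R (not isolated) | O=C1CC[C@@H]2CC3=C(O[C@@]2(C)CC[C@@H]2[C@H]1CC2(C)C)C(C)(C)C(=O)C(C(=O)C(C)C)=C3O | intermediate
22 | trans-fused C2 ketone; 5R,10S,14R,15S | O=C1CC[C@@H]2CC3=C(O[C@@]2(C)CC[C@@H]2[C@@H]1CC2(C)C)C(C)(C)C(=O)C(C(=O)C(C)C)=C3O | intermediate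
23 | CNP0497637.1; 5R,10S,14R,15S, exocyclic methylene on C2 | C=C1CC[C@@H]2CC3=C(O[C@@]2(C)CC[C@@H]2[C@@H]1CC2(C)C)C(C)(C)C(=O)C(C(=O)C(C)C)=C3O | target

**Count**

Total steps: 15. Longest linear sequence: 13 (steps 3 to 15, from geraniol).

**Steps most likely to fail**

1. Step 11. Intermolecular alkyne–alkene coupling and oligomerisation may outrun the nine-membered ring closure, the aliphatic alkyne may be hydrated or left unreacted, or the two alkene faces may react without discrimination so that C14 forms as a mixture. Fallback: the enyne disconnection is given up and the carbocyclic part is bought. The route is left at 4, which is heated with paraformaldehyde (NaOAc, AcOH, 80 °C) in the presence of (−)-β-caryophyllene (C=C1CC/C=C(C)/CC[C@@H]2[C@@H]1CC2(C)C). Knoevenagel condensation should give the o-quinone methide 5-hydroxy-2,2-dimethyl-6-methylidene-4-(2-methylpropanoyl)cyclohex-4-ene-1,3-dione F1, which is trapped as it forms by the endocyclic E-alkene in a hetero-Diels–Alder reaction. This comes back to the route at 23, which would have to be separated from the diastereomer that arises from the other ring conformer of the diene partner.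

2. Step 7. The tertiary carbinol may ionise under acid (elimination, loss of the C10 configuration), or the hemiketal may form at the acyl-side carbonyl C31 and lead to the regioisomeric pyran. Fallback: setting out from 12, the free, non-chelated enol hydroxyl on C8 is methylated with TMSCHN2 (toluene/MeOH, 0 °C) to give the C8 methyl enol ether of the C-alkylated trione F2. Vinylogous transesterification (CSA cat., 5 Å MS, toluene, 50 °C) then lets the tertiary hydroxyl displace methanol by addition–elimination at C8. This fixes the site of closure, needs no water-forming step and a weaker acid, and comes back to the route at 13.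

3. Step 15. The ylide may act only as a base (enolisation of the hindered nine-membered ketone, precipitation of the trionate salt), so that olefination stalls. Fallback: setting out from 22, (trimethylsilyl)methyllithium with CeCl3 (THF, −78 °C, excess to cover the enol proton) adds to the C2 ketone to give the β-hydroxysilane, the C2 tertiary carbinol bearing a (trimethylsilyl)methyl group F3. Elimination with KH (THF, 0 → 23 °C, Peterson olefination) then comes back to the route at 23.

**Further compounds**

F1 | step 11 | 5-hydroxy-2,2-dimethyl-6-methylidene-4-(2-methylpropanoyl)cyclohex-4-ene-1,3-dione (o-quinone methide, trapped in situ) | C=C1C(=O)C(C)(C)C(=O)C(C(=O)C(C)C)=C1O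
F2 | step 7 | C8 methyl enol ether of the C-alkylated trione 12 | O1CCOC1CC[C@H](CC2=C(OC)C(C)(C)C(=O)C(C(=O)C(C)C)=C2O)[C@@](C)(O)CCC=C(C)C
F3 | step 15 | β-hydroxysilane from 22, C2 carbinol bearing a (trimethylsilyl)methyl group, C2 configuration open | C[Si](C)(C)CC1(O)CC[C@@H]2CC3=C(O[C@@]2(C)CC[C@@H]2[C@@H]1CC2(C)C)C(C)(C)C(=O)C(C(=O)C(C)C)=C3O
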